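The B-ring chroman's dihydropyran is cut into a 2-fluorobenzyl unit and isobutylene oxide. O1–C2(CH3)2–C3 of that ring is the intact epoxide, and benzylic C4 with ortho C8a of ring B (a C–F carbon in the precursor) form a 1,3-nucleophile/electrophile pair. One domino operation (copper-catalysed epoxide opening by a benzylic Grignard reagent, then intramolecular SNAr) forms C4–C3 and O1–C8a and should give 6-bromo-2,2-dimethylchroman from 5-bromo-2-fluorobenzyl bromide. This bromide α-arylates a Claisen-derived 8-prenylchroman-4-one. The labile C3 centre is set late by transfer-hydrogenative dynamic kinetic resolution and reoxidation, before a buffered desilylation.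

Key step: step 1

Remark: locants in step 1 refer to the 2,2-dimethylchroman unit; from step 2 on they refer to the chroman-4-one (isoflavanone) core. Compounds 1, 2, 7 and 8 are taken as purchasable. The (R,R) catalyst in step 6 is assigned by analogy with 1-tetralone-type ketones.

Step 1
Reactants: 1 4-bromo-2-(bromomethyl)-1-fluorobenzene (5-bromo-2-fluorobenzyl bromide); 2 2,2-dimethyloxirane (isobutylene oxide)
Product: 6 6-bromo-2,2-dimethylchroman, via benzylic Grignard reagent 3 (not isolated), via bromomagnesium alkoxide 4 (not isolated), via potassium alkoxide 5 (not isolated)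
Conditions: Mg, 2-MeTHF, 0 °C (slow addition of 1); CuI (10 mol %), 2, −30 °C to rt; then KOt-Bu (1.2 equiv), DMPU, 70 °C; aq NH4Cl
Reagents that add atoms: none
Why: Magnesium inserts into the benzylic C–Br bond of 1 (faster than into the aryl C–Br bond at 0 °C) and the resulting 3, as a cuprate formed with catalytic CuI, opens 2 by SN2 attack at its unhindered CH2 terminus, creating the C4–C3 bond and the tertiary alkoxide 4; exchange of magnesium for potassium with KOt-Bu gives the more nucleophilic alkoxide 5, which attacks the fluorine-bearing carbon and expels fluoride through a Meisenheimer intermediate, creating the O1–C8a bond. The closest known reaction types are the copper-catalysed opening of epoxides by Grignard reagents and the alkoxide-mediated intramolecular SNAr of 3-(2-fluorophenyl)propanols to chromans, here run as one domino [3+3] annulation. The single ring is closed in the 6-exo-trig mode (addition–elimination at an aromatic sp2 carbon), helped by the gem-dimethyl group on the carbinol carbon. No stereocenter is formed. The step needs regioselective epoxide opening, which the primary versus quaternary termini of 2 and copper catalysis at low temperature should secure against rearrangement to isobutyraldehyde, and it needs substitution at C–F and not at C–Br, which is secured because fluoride is the better leaving group in addition–elimination, sits para to the weakly activating bromine and is the only halogen within reach of the tether.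

Step 2
Reactants: 7 7-hydroxychroman-4-one; 8 tert-butyl 2-methylbut-3-en-2-yl carbonate
Product: 9 7-[(2-methylbut-3-en-2-yl)oxy]chroman-4-one
Conditions: Pd(PPh3)4 (2 mol %), THF, 0 °C
Reagents that add atoms: none
Why: Decarboxylative Tsuji–Trost O-allylation, in which zerovalent palladium ionises 8 to a 1,1-dimethyl-π-allyl complex and tert-butoxide, the latter deprotonates the acidic phenol, and the phenoxide attacks the more substituted allyl terminus under kinetic control at low temperature to give the tertiary allyl aryl ether.

Step 3
Reactants: 9 7-[(2-methylbut-3-en-2-yl)oxy]chroman-4-one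
Product: 11 7-hydroxy-8-(3-methylbut-2-en-1-yl)chroman-4-one, via ortho-dienone 10 (not isolated)
Conditions: PhNEt2, 170 °C
Reagents that add atoms: none
Why: Aromatic Claisen rearrangement, whose [3,3] shift inverts the allyl unit so that the tertiary ether delivers a normal prenyl group, and which should go to C8 and not C6 because donation from ring oxygen O1 into the C4 carbonyl raises the double-bond character of C7–C8 (as in 7-allyloxycoumarins and chromones), after which dienone 10 tautomerises to the phenol.

Step 4
Reactants: 11 7-hydroxy-8-(3-methylbut-2-en-1-yl)chroman-4-one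
Product: 12 8-(3-methylbut-2-en-1-yl)-7-[(triisopropylsilyl)oxy]chroman-4-one
Conditions: TIPSCl, imidazole, DMF, rt
Reagents that add atoms: triisopropylsilyl chloride, CC(C)[Si](Cl)(C(C)C)C(C)C
Why: Standard imidazole-mediated silylation of a phenol, the bulky silyl ether being chosen because it should survive alkoxide base in step 5 and can be removed at the end without mineral acid (which would cyclise the ortho-prenyl phenol) and without free base (which would racemise C3).

Step 5
Reactants: 12 8-(3-methylbut-2-en-1-yl)-7-[(triisopropylsilyl)oxy]chroman-4-one; 6 6-bromo-2,2-dimethylchroman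
Product: 13 rac-3-(2,2-dimethylchroman-6-yl)-8-(3-methylbut-2-en-1-yl)-7-[(triisopropylsilyl)oxy]chroman-4-one
Conditions: Pd(OAc)2 (5 mol %), P(t-Bu)3·HBF4 (10 mol %), NaOt-Bu (2.2 equiv), toluene, 70 °C; aq NH4Cl
Reagents that add atoms: none
Why: Palladium-catalysed α-arylation of a ketone enolate (Buchwald–Hartwig type, known for chroman-4-ones as a route to isoflavanones) by oxidative addition of 6, transmetalation with the sodium enolate of 12 and reductive elimination, the more acidic product being held as its enolate so that a second arylation is suppressed and C3 deliberately formed racemic.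

Step 6
Reactants: 13 rac-3-(2,2-dimethylchroman-6-yl)-8-(3-methylbut-2-en-1-yl)-7-[(triisopropylsilyl)oxy]chroman-4-one
Product: 14 (3R,4R)-3-(2,2-dimethylchroman-6-yl)-8-(3-methylbut-2-en-1-yl)-7-[(triisopropylsilyl)oxy]chroman-4-ol (cis)
Conditions: RuCl[(R,R)-TsDPEN](p-cymene) (2 mol %), HCO2H/Et3N (5:2), EtOAc, 40 °C
Reagents that add atoms: none
Why: Noyori–Ikariya asymmetric transfer hydrogenation with dynamic kinetic resolution, a reaction type known for isoflavanones, in which Et3N racemises the acidic C3 centre quickly, the (R,R) catalyst delivers hydride to one carbonyl face (C4 becomes R) and reduces much faster the enantiomer whose 3-aryl group lies anti to the incoming hydride, so that C3 (R) is set by catalyst control and the cis relation by the substrate.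

Step 7
Reactants: 14 (3R,4R)-3-(2,2-dimethylchroman-6-yl)-8-(3-methylbut-2-en-1-yl)-7-[(triisopropylsilyl)oxy]chroman-4-ol
Product: 15 (3R)-3-(2,2-dimethylchroman-6-yl)-8-(3-methylbut-2-en-1-yl)-7-[(triisopropylsilyl)oxy]chroman-4-one
Conditions: Dess–Martin periodinane, CH2Cl2, 0 °C to rt
Reagents that add atoms: none
Why: Dess–Martin oxidation of the benzylic secondary alcohol under neutral, non-enolising conditions removes the auxiliary C4 stereocenter and should leave the adjacent C3 configuration (R) untouched, while the prenyl alkene and the silyl ether are inert.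

Step 8
Reactants: 15 (3R)-3-(2,2-dimethylchroman-6-yl)-8-(3-methylbut-2-en-1-yl)-7-[(triisopropylsilyl)oxy]chroman-4-one
Product: 16 (3R)-3-(2,2-dimethyl-3,4-dihydro-2H-chromen-6-yl)-7-hydroxy-8-(3-methylbut-2-en-1-yl)-2,3-dihydro-4H-chromen-4-one (CNP0139927.1)
Conditions: TBAF, AcOH (1:1), THF, 0 °C
Reagents that add atoms: none
Why: Fluoride cleavage of the aryl silyl ether (Si–F bond formation with a para-acyl phenoxide as a good leaving group), buffered with acetic acid so that neither fluoride nor the liberated phenoxide acts as a base on the enolisable C3–H and no mineral acid is present to cyclise the prenyl phenol.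

Compound list
1 | 4-bromo-2-(bromomethyl)-1-fluorobenzene (5-bromo-2-fluorobenzyl bromide) | Fc1ccc(Br)cc1CBr | starting material
2 | 2,2-dimethyloxirane (isobutylene oxide) | CC1(C)CO1 | starting material
3 | (5-bromo-2-fluorobenzyl)magnesium bromide | Fc1ccc(Br)cc1C[Mg]Br | intermediate
4 | bromomagnesium 4-(5-bromo-2-fluorophenyl)-2-methylbutan-2-olate | CC(C)(CCc1cc(Br)ccc1F)O[Mg]Br | intermediate
5 | potassium 4-(5-bromo-2-fluorophenyl)-2-methylbutan-2-olate | CC(C)(CCc1cc(Br)ccc1F)[O-].[K+] | intermediate
6 | 6-bromo-2,2-dimethylchroman (6-bromo-2,2-dimethyl-3,4-dihydro-2H-chromene) | CC1(C)CCc2cc(Br)ccc2O1 | intermediate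
7 | 7-hydroxychroman-4-one | O=C1CCOc2cc(O)ccc12 | starting material
8 | tert-butyl 2-methylbut-3-en-2-yl carbonate | C=CC(C)(C)OC(=O)OC(C)(C)C | starting material
9 | 7-[(2-methylbut-3-en-2-yl)oxy]chroman-4-one | C=CC(C)(C)Oc1ccc2c(c1)OCCC2=O | intermediate
10 | 8-(3-methylbut-2-en-1-yl)-2,3-dihydro-4H-chromene-4,7(8H)-dione (ortho-dienone, racemic at C8) | CC(C)=CCC1C(=O)C=CC2=C1OCCC2=O | intermediate
11 | 7-hydroxy-8-(3-methylbut-2-en-1-yl)chroman-4-one | CC(C)=CCc1c(O)ccc2c1OCCC2=O | intermediate
12 | 8-(3-methylbut-2-en-1-yl)-7-[(triisopropylsilyl)oxy]chroman-4-one | CC(C)=CCc1c(O[Si](C(C)C)(C(C)C)C(C)C)ccc2c1OCCC2=O | intermediate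
13 | rac-3-(2,2-dimethylchroman-6-yl)-8-(3-methylbut-2-en-1-yl)-7-[(triisopropylsilyl)oxy]chroman-4-one | CC(C)=CCc1c(O[Si](C(C)C)(C(C)C)C(C)C)ccc2c1OCC(c1ccc3c(c1)CCC(C)(C)O3)C2=O | intermediate
14 | (3R,4R)-3-(2,2-dimethylchroman-6-yl)-8-(3-methylbut-2-en-1-yl)-7-[(triisopropylsilyl)oxy]chroman-4-ol (cis) | CC(C)=CCc1c(O[Si](C(C)C)(C(C)C)C(C)C)ccc2c1OC[C@@H](c1ccc3c(c1)CCC(C)(C)O3)[C@H]2O | intermediate
15 | (3R)-3-(2,2-dimethylchroman-6-yl)-8-(3-methylbut-2-en-1-yl)-7-[(triisopropylsilyl)oxy]chroman-4-one | CC(C)=CCc1c(O[Si](C(C)C)(C(C)C)C(C)C)ccc2c1OC[C@@H](c1ccc3c(c1)CCC(C)(C)O3)C2=O | intermediate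
16 | (3R)-3-(2,2-dimethyl-3,4-dihydro-2H-chromen-6-yl)-7-hydroxy-8-(3-methylbut-2-en-1-yl)-2,3-dihydro-4H-chromen-4-one (CNP0139927.1) | CC(C)=CCc1c(O)ccc2c1OC[C@@H](c1ccc3c(c1)CCC(C)(C)O3)C2=O | target

Total step count: 8. Longest linear sequence: 7 steps (steps 2 to 8, from 7); step 1 is a one-step branch that joins at step 5.

Steps most likely to fail

Step 1 (key step). The ring closure is the weak point: addition–elimination at a fluoroarene activated only by a para bromine may be slower than base-induced dehydrohalogenation to an aryne or intermolecular attack by tert-butoxide. Homocoupling during magnesium insertion could also erode the first half. The fallback keeps the same two bonds but makes them in two operations, with a copper-catalysed C–O coupling in place of SNAr. It sets out from 2: purchased 1,4-dibromo-2-(bromomethyl)benzene F1 is converted with Mg (2-MeTHF, 0 °C) into (2,5-dibromobenzyl)magnesium bromide F2, which opens 2 under CuI catalysis, and aqueous work-up should give isolated 4-(2,5-dibromophenyl)-2-methylbutan-2-ol F3. Ullmann-type intramolecular etherification (CuI, 1,10-phenanthroline, Cs2CO3, toluene, 110 °C), in which the copper alkoxide can reach only the ortho bromine, would close the ring and come back to the route at 6.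

Step 5. Under NaOt-Bu the chromanone enolate may open ring C by E1cB expulsion of the aryloxide, the silyl ether may be lost to alkoxide, or a second arylation may follow the first. The fallback avoids free enolate and strong base. It sets out from 12: TMSOTf/Et3N (CH2Cl2, 0 °C) should give triisopropyl{[8-(3-methylbut-2-en-1-yl)-4-[(trimethylsilyl)oxy]-2H-chromen-7-yl]oxy}silane F4, which is coupled with 6 through its tin enolate (Pd(OAc)2, P(t-Bu)3, Bu3SnF, toluene, 85 °C) and comes back at 13.

Step 2. Zerovalent palladium may re-ionise the electron-poor tertiary allyl aryl ether, so that the kinetic branched ether drifts to the linear prenyl ether, which would give the wrong (reverse) prenyl group in step 3. The fallback makes the tertiary ether without a π-allyl intermediate. It sets out from 7: 3-chloro-3-methylbut-1-yne with DBU and catalytic CuCl2·2H2O (MeCN, 0 °C) should give 7-[(2-methylbut-3-yn-2-yl)oxy]chroman-4-one F5, and semi-hydrogenation (H2, Pd/CaCO3 poisoned with Pb(OAc)2, quinoline, EtOAc) comes back at 9.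

Further compounds
F1 | step 1 | 1,4-dibromo-2-(bromomethyl)benzene (purchased) | BrCc1cc(Br)ccc1Br
F2 | step 1 | (2,5-dibromobenzyl)magnesium bromide | Br[Mg]Cc1cc(Br)ccc1Br
F3 | step 1 | 4-(2,5-dibromophenyl)-2-methylbutan-2-ol | CC(C)(O)CCc1cc(Br)ccc1Br
F4 | step 5 | triisopropyl{[8-(3-methylbut-2-en-1-yl)-4-[(trimethylsilyl)oxy]-2H-chromen-7-yl]oxy}silane | CC(C)=CCc1c(O[Si](C(C)C)(C(C)C)C(C)C)ccc2c1OCC=C2O[Si](C)(C)C
F5 | step 2 | 7-[(2-methylbut-3-yn-2-yl)oxy]chroman-4-one | C#CC(C)(C)Oc1ccc2c(c1)OCCC2=O
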